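C11=C12 and C11'=C12' are cut as Horner–Wadsworth–Emmons (HWE) olefinations around 2,7-dimethylocta-2,4,6-trienedial (C12–C12'). C8'–C9' is cut as a Sonogashira coupling and C8–C9 as a Nozaki–Hiyama–Kishi coupling. One C4 iodo phosphonate supplies both C9–C11 and C9'–C11', which leaves two C11 termini (carotenoid numbering throughout).
Enabling feature: ring A (C1–C6, epoxide) and ring B (C1'–C6', acetate) are the same carbocycle. Each has CMe2 at C1, a carbinol at C3 between the C2 and C4 methylenes, and a methyl-bearing C5 joined to a fully substituted C6 that carries C7. C3 and C3' have the same arrangement in space; the descriptors S and R differ only because of the epoxide oxygen. One hydroxycyclohexene ester therefore serves both ends.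
That ring is cut at C3–C4 to an acyclic aldehyde ester, built from prenol and 3-methylbut-2-enoic acid by Ireland–Claisen rearrangement and aldehyde-selective Wacker oxidation.
Forward, the carbocycle is closed once and then divided. One portion becomes the C7'≡C8' enyne acetate (ring B). The other becomes the allylic alcohol, then the oxirane ring, then the C8 aldehyde (ring A). The chain is joined in the order C8'–C9', C11'=C12', C8–C9, C11=C12.
Stereochemistry: C3 and C3' come from the chiral acid in the ring closure, and C5 and C6 from the tartrate in the Sharpless epoxidation. C9=C10 and C9'=C10' come from syn hydrozirconation, the C13, C15 and C13' alkenes from the dialdehyde, and C11=C12 and C11'=C12' from E-selective olefinations.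

Key step: step 5

Assumption: the sense of induction of the confined acid cannot be derived from a model for this substrate class; both catalyst antipodes come from (R)- and (S)-BINOL, and the antipode that leads to the (R)-carbinol is meant wherever the catalyst is named.

Step 1
Reactants: 1 prenol (3-methylbut-2-en-1-ol); 2 3-methylbut-2-enoic acid
Product: 3 3-methylbut-2-en-1-yl 3-methylbut-2-enoate (prenyl senecioate)
Conditions: dicyclohexylcarbodiimide, DMAP (cat.), CH2Cl2, 0 °C to rt
Reagents that add atoms: none
Why: Steglich esterification couples the two C5 units under neutral conditions, and any ester that slips out of conjugation under DMAP feeds the same dienolate in step 2.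

Step 2
Reactants: 3 prenyl senecioate
Product: 6 (±)-3,3-dimethyl-2-(prop-1-en-2-yl)pent-4-enoic acid, via silyl ketene acetal 4 (not isolated), via trimethylsilyl ester 5 (not isolated)
Conditions: LiN(i-Pr)2, THF, −78 °C; Me3SiCl; −78 °C to reflux; then 1 M HCl
Reagents that add atoms: chlorotrimethylsilane, C[Si](C)(C)Cl (its silyl group is carried only by 4 and 5)
Why: Ireland–Claisen rearrangement: γ-deprotonation gives the extended enolate, O-silylation traps it as ketene acetal 4, and the chair-like [3,3] shift joins the α-carbon (future C6) to the dimethyl-substituted allyl terminus (future C1), which creates the quaternary carbon, the isopropenyl group and the vinyl group at once; the single stereocentre forms as a racemate, which step 5 tolerates.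

Step 3
Reactants: 6 (±)-3,3-dimethyl-2-(prop-1-en-2-yl)pent-4-enoic acid
Product: 7 methyl (±)-3,3-dimethyl-2-(prop-1-en-2-yl)pent-4-enoate
Conditions: MeI, K2CO3, DMF, rt
Reagents that add atoms: iodomethane, IC
Why: SN2 O-methylation of the carboxylate needs neither acid nor strong base, so the isopropenyl double bond should stay out of conjugation with the ester.

Step 4
Reactants: 7 methyl (±)-3,3-dimethyl-2-(prop-1-en-2-yl)pent-4-enoate
Product: 8 methyl (±)-3,3-dimethyl-5-oxo-2-(prop-1-en-2-yl)pentanoate
Conditions: PdCl2(PhCN)2 (cat.), CuCl2·2H2O (cat.), AgNO2 (cat.), O2 (1 atm), t-BuOH/MeNO2, rt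
Reagents that add atoms: dioxygen, O=O
Why: Nitrite-modified, aldehyde-selective Wacker-type oxidation, established for vinyl groups on quaternary carbons: the neopentyl surroundings steer oxygen to the terminal carbon, the 1,1-disubstituted isopropenyl group binds divalent palladium poorly, and the aldehyde (C3) is reached without a δ-hydroxy ester that the gem-dimethyl group would drive to the lactone.

Step 5
Reactants: 8 methyl (±)-3,3-dimethyl-5-oxo-2-(prop-1-en-2-yl)pentanoate
Product: 9 methyl (R)-4-hydroxy-2,6,6-trimethylcyclohex-1-ene-1-carboxylate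
Conditions: chiral confined imidodiphosphorimidate acid (BINOL-derived, 3,3'-aryl walls, N-triflyl core, 5 mol %), 5 Å MS, CHCl3/methylcyclohexane, −20 °C to rt
Reagents that add atoms: none
Why: Proposed new method: the confined acid activates the aldehyde of 8 inside its chiral pocket, the CH2 terminus of the isopropenyl group (C4) adds to the carbonyl carbon (C3) in the Markovnikov sense, and the tertiary C5 cation, paired with the chiral anion, loses the C6 proton to leave the C5=C6 enoate. The nearest known reaction type is the acid-induced carbonyl-ene (Prins) ring closure of unsaturated aldehydes, with the citronellal-to-isopulegol cyclisation as the textbook case and confined BINOL-derived Brønsted acids as its enantioselective form; not yet shown are a tether on the internal alkene carbon under such catalysis, an ester on the allylic carbon and the convergent use of a racemic substrate. The one ring closes 6-endo-trig at the alkene (C4 and C5 both become ring members) and 6-exo-trig at the carbonyl group, assisted by the gem-dimethyl group at C1. The one new stereocentre, C3, is controlled by the catalyst, which has to present the same aldehyde face to C4 for both enantiomers of 8; the old centre C6 stands 1,4 to C3, away from the forming bond, and vanishes on proton loss, so both enantiomers of 8 end in the same product. The step needs regioselective proton loss: the exocyclic and C4=C5 isomers are unconjugated, more basic alkenes that the same acid can protonate back to the C5 cation, whereas the tetrasubstituted, ester-conjugated alkene of 9 is the least basic isomer and serves as the thermodynamic sink. Chemoselectivity rests on the confined pocket and the low temperature, which should suppress acetal formation between 9 and 8 and ionisation of the homoallylic carbinol.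

Step 6
Reactants: 9 methyl (R)-4-hydroxy-2,6,6-trimethylcyclohex-1-ene-1-carboxylate
Product: 10 methyl (R)-4-(tert-butyldimethylsilyloxy)-2,6,6-trimethylcyclohex-1-ene-1-carboxylate
Conditions: TBSCl, imidazole, DMF, rt
Reagents that add atoms: tert-butylchlorodimethylsilane, CC(C)(C)[Si](C)(C)Cl
Why: Standard silylation of the unhindered secondary alcohol masks C3–OH against hydride, oxidants and organometallic reagents without touching the stereocentre.

Step 7
Reactants: 10 silyl ether ester
Product: 11 [(R)-4-(tert-butyldimethylsilyloxy)-2,6,6-trimethylcyclohex-1-en-1-yl]methanol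
Conditions: i-Bu2AlH (2.5 equiv), CH2Cl2, −78 to 0 °C; aq. potassium sodium tartrate
Reagents that add atoms: none
Why: 1,2-Reduction of the hindered enoate with i-Bu2AlH gives the primary allylic alcohol, which is the handle for directed epoxidation (ring A) and the precursor of the C7' aldehyde (ring B).

Step 8
Reactants: 11 allylic alcohol (first portion)
Product: 12 (R)-4-(tert-butyldimethylsilyloxy)-2,6,6-trimethylcyclohex-1-ene-1-carbaldehyde
Conditions: activated MnO2, CH2Cl2, rt
Reagents that add atoms: none
Why: MnO2 oxidation of an allylic alcohol stops at the enal and leaves the silyl ether alone.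

Step 9
Reactants: 12 enal
Product: 13 tert-butyl{[(R)-4-ethynyl-3,5,5-trimethylcyclohex-3-en-1-yl]oxy}dimethylsilane
Conditions: (MeO)2P(O)CHN2, KOt-Bu, THF, −78 °C (anion pre-formed), then 12, −78 °C to rt
Reagents that add atoms: dimethyl (diazomethyl)phosphonate, COP(=O)(OC)C=[N+]=[N-]
Why: Seyferth–Gilbert homologation: the phosphonate anion adds to the aldehyde, cycloelimination gives the diazoalkene, and nitrogen loss followed by a 1,2-hydrogen shift in the alkylidene carbene delivers the C7'≡C8' alkyne; the methanol-free protocol avoids conjugate addition, and pre-forming the anion keeps free base away from the C4' protons.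

Step 10
Reactants: 13 silylated enyne
Product: 14 (R)-4-ethynyl-3,5,5-trimethylcyclohex-3-en-1-ol
Conditions: Bu4NF, THF, rt
Reagents that add atoms: none
Why: Fluoride-induced desilylation, to which nothing else in 13 responds.

Step 11
Reactants: 14 hydroxy enyne
Product: 15 (R)-4-ethynyl-3,5,5-trimethylcyclohex-3-en-1-yl acetate
Conditions: Ac2O, pyridine, DMAP (cat.), CH2Cl2, rt
Reagents that add atoms: acetic anhydride, CC(=O)OC(C)=O
Why: DMAP-catalysed acetylation installs the C3' acetate with retention, at a point after which only acetate-tolerant reactions follow on this branch.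

Step 12
Reactants: 16 but-2-yn-1-ol
Product: 18 (E)-3-iodobut-2-en-1-ol, via alkenylzirconocene 17 (not isolated)
Conditions: Cp2Zr(H)Cl (2.2 equiv, the first equivalent is consumed by the hydroxyl group), THF, rt, dark; then I2, 0 °C
Reagents that add atoms: iodine, [I][I]; Cp2Zr(H)Cl, [H][Zr](Cl)(C1C=CC=C1)C1C=CC=C1 (zirconium is carried only by 17)
Why: Hydrozirconation–iodination: syn addition of Zr–H places zirconium on the methyl-bearing alkyne carbon, remote from the bulky zirconium alkoxide, and iodinolysis with retention fixes the E geometry that becomes C9=C10 and C9'=C10'.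

Step 13
Reactants: 18 (E)-3-iodobut-2-en-1-ol
Product: 19 (E)-1-bromo-3-iodobut-2-ene
Conditions: CBr4, PPh3, CH2Cl2, 0 °C
Reagents that add atoms: tetrabromomethane, BrC(Br)(Br)Br
Why: Appel bromination converts the primary allylic alcohol by SN2 under neutral conditions, so neither the alkene geometry nor the C–I bond should be affected.

Step 14
Reactants: 19 (E)-1-bromo-3-iodobut-2-ene
Product: 20 diethyl [(E)-3-iodobut-2-en-1-yl]phosphonate
Conditions: P(OEt)3 (neat), 110 °C
Reagents that add atoms: triethyl phosphite, CCOP(OCC)OCC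
Why: Michaelis–Arbuzov reaction at the primary allylic bromide, with the alkenyl iodide inert to the phosphite.

Step 15
Reactants: 15 acetoxy enyne; 20 iodo phosphonate
Product: 21 diethyl {(E)-5-[(R)-4-acetoxy-2,6,6-trimethylcyclohex-1-en-1-yl]-3-methylpent-2-en-4-yn-1-yl}phosphonate
Conditions: PdCl2(PPh3)2 (cat.), CuI (cat.), Et3N, THF, rt, degassed
Reagents that add atoms: none
Why: Sonogashira coupling forms C8'–C9' with retention of the E geometry of the alkenyl iodide, under amine-base conditions that spare acetate and phosphonate.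

Step 16
Reactants: 21 C15 phosphonate; 22 (2E,4E,6E)-2,7-dimethylocta-2,4,6-trienedial
Product: 23 (2E,4E,6E,8E,10E)-13-[(R)-4-acetoxy-2,6,6-trimethylcyclohex-1-en-1-yl]-2,7,11-trimethyltrideca-2,4,6,8,10-pentaen-12-ynal (C25 aldehyde)
Conditions: NaN(SiMe3)2 (0.95 equiv), THF, −78 °C; cannulated into 22 (3 equiv), −78 to 0 °C, dark
Reagents that add atoms: none
Why: HWE olefination of an allylic phosphonate anion gives the E C11'=C12' alkene; inverse addition to excess symmetrical dialdehyde favours mono-olefination, low temperature and the small phosphoryl group should limit rotation about C9'=C10' in the delocalised anion, and the slight deficit of base protects the acetate.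

Step 17
Reactants: 11 allylic alcohol (second portion)
Product: 24 [(1R,4S,6R)-4-(tert-butyldimethylsilyloxy)-2,2,6-trimethyl-7-oxabicyclo[4.1.0]heptan-1-yl]methanol
Conditions: Ti(Oi-Pr)4 (20 mol %), D-(−)-diethyl tartrate (24 mol %), t-BuOOH, 4 Å MS, CH2Cl2, −20 °C
Reagents that add atoms: tert-butyl hydroperoxide, CC(C)(C)OO
Why: Katsuki–Sharpless asymmetric epoxidation: the primary allylic alcohol binds titanium, and the D-(−)-tartrate, the series that makes the hydroxymethyl-bearing epoxide carbon R, delivers oxygen to the C5=C6 face anti to the C3 silyl ether, which sets C5 and C6 together under reagent control.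

Step 18
Reactants: 24 epoxy alcohol
Product: 25 (1S,4S,6R)-4-(tert-butyldimethylsilyloxy)-2,2,6-trimethyl-7-oxabicyclo[4.1.0]heptane-1-carbaldehyde
Conditions: Dess–Martin periodinane, NaHCO3, CH2Cl2, 0 °C to rt
Reagents that add atoms: none
Why: Buffered Dess–Martin oxidation handles the neopentyl-type primary alcohol without acid that could open the epoxide, and the aldehyde has no α-hydrogen to epimerise.

Step 19
Reactants: 25 epoxy aldehyde
Product: 26 (1S,4S,6R)-4-(tert-butyldimethylsilyloxy)-1-ethenyl-2,2,6-trimethyl-7-oxabicyclo[4.1.0]heptane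
Conditions: MePPh3Br, KOt-Bu, THF, 0 °C
Reagents that add atoms: methyltriphenylphosphonium bromide, C[P+](c1ccccc1)(c1ccccc1)c1ccccc1.[Br-]
Why: Wittig methylenation of a non-enolisable aldehyde adds C8 and leaves the epoxide untouched.

Step 20
Reactants: 26 vinyl epoxide
Product: 28 2-[(1S,4S,6R)-4-(tert-butyldimethylsilyloxy)-2,2,6-trimethyl-7-oxabicyclo[4.1.0]heptan-1-yl]ethanol, via B-alkyl-9-BBN adduct 27 (not isolated)
Conditions: 9-BBN, THF, 0 °C to rt; then aq. NaOH, H2O2, 0 °C
Reagents that add atoms: hydrogen peroxide, OO; 9-borabicyclo[3.3.1]nonane, B1C2CCCC1CCC2 (boron is carried only by 27)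
Why: Hydroboration–oxidation: the bulky borane places boron on the terminal carbon (C8) of the vinyl group next to the quaternary C6, and the tetrasubstituted epoxide and the silyl ether are inert to 9-BBN and cold alkaline peroxide.

Step 21
Reactants: 28 primary alcohol
Product: 29 2-[(1S,4S,6R)-4-(tert-butyldimethylsilyloxy)-2,2,6-trimethyl-7-oxabicyclo[4.1.0]heptan-1-yl]acetaldehyde
Conditions: Dess–Martin periodinane, NaHCO3, CH2Cl2, 0 °C; used at once
Reagents that add atoms: none
Why: Buffered Dess–Martin oxidation needs no amine base, so the β,γ-epoxy aldehyde should not suffer enolisation and epoxide opening.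

Step 22
Reactants: 29 C8 aldehyde; 20 iodo phosphonate
Product: 30 diethyl {(E)-4-hydroxy-3-methyl-5-[(1S,4S,6R)-4-(tert-butyldimethylsilyloxy)-2,2,6-trimethyl-7-oxabicyclo[4.1.0]heptan-1-yl]pent-2-en-1-yl}phosphonate (C8 epimers)
Conditions: CrCl2 (4 equiv), NiCl2 (cat.), DMF, rt
Reagents that add atoms: none
Why: Nozaki–Hiyama–Kishi coupling: zerovalent nickel inserts into the C–I bond with retention, and transmetalation to trivalent chromium gives a non-basic alkenyl nucleophile that adds to the enolisable aldehyde (C8–C9) without touching the epoxide or the acidic CH2P group; the C8 carbinol forms as an epimer mixture that step 24 erases.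

Step 23
Reactants: 30 hydroxy phosphonate
Product: 31 diethyl {(E)-4-hydroxy-5-[(1S,4S,6R)-4-hydroxy-2,2,6-trimethyl-7-oxabicyclo[4.1.0]heptan-1-yl]-3-methylpent-2-en-1-yl}phosphonate (C8 epimers)
Conditions: Bu4NF, THF, 0 °C to rt
Reagents that add atoms: none
Why: Fluoride desilylation is placed here because C8 is still a carbinol, so no base-labile β,γ-epoxy ketone and no acetate is exposed to the basic fluoride.

Step 24
Reactants: 31 diol
Product: 32 diethyl {(E)-5-[(1S,4S,6R)-4-hydroxy-2,2,6-trimethyl-7-oxabicyclo[4.1.0]heptan-1-yl]-3-methyl-4-oxopent-2-en-1-yl}phosphonate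
Conditions: activated MnO2, CH2Cl2, rt
Reagents that add atoms: none
Why: Chemoselective MnO2 oxidation converts only the allylic C8 carbinol under neutral conditions and leaves the saturated C3 carbinol and the epoxide intact.

Step 25
Reactants: 32 C15 keto phosphonate; 23 C25 aldehyde
Product: 33 (3S,5R,6S,3'R)-3'-acetoxy-5,6-epoxy-3-hydroxy-7',8'-didehydro-5,6,7,8-tetrahydro-β,β-caroten-8-one (CNP0217594.1)
Conditions: LiCl, DBU, THF/MeCN, 0 °C to rt, argon, dark
Reagents that add atoms: none
Why: Vinylogous HWE olefination under Masamune–Roush conditions: the C11 protons, activated by the phosphoryl group and by the enone, are far more acidic than the hindered C7 protons, so the mild amine base should form only the extended anion, which attacks the aldehyde through C11 to give the E C11=C12 alkene while the free C3–OH, the acetate and the epoxide remain untouched.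

Compound list
1 | prenol (3-methylbut-2-en-1-ol) | CC(C)=CCO | starting material
2 | 3-methylbut-2-enoic acid | CC(C)=CC(=O)O | starting material
3 | 3-methylbut-2-en-1-yl 3-methylbut-2-enoate | CC(C)=CCOC(=O)C=C(C)C | intermediate
4 | trimethyl{[3-methyl-1-(3-methylbut-2-enyloxy)buta-1,3-dienyl]oxy}silane (silyl ketene acetal) | C=C(C)C=C(O[Si](C)(C)C)OCC=C(C)C | intermediate
5 | trimethylsilyl 3,3-dimethyl-2-(prop-1-en-2-yl)pent-4-enoate (racemic) | C=CC(C)(C)C(C(C)=C)C(=O)O[Si](C)(C)C | intermediate
6 | 3,3-dimethyl-2-(prop-1-en-2-yl)pent-4-enoic acid (racemic) | C=CC(C)(C)C(C(C)=C)C(=O)O | intermediate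
7 | methyl 3,3-dimethyl-2-(prop-1-en-2-yl)pent-4-enoate (racemic) | COC(=O)C(C(C)=C)C(C)(C)C=C | intermediate
8 | methyl 3,3-dimethyl-5-oxo-2-(prop-1-en-2-yl)pentanoate (racemic) | COC(=O)C(C(C)=C)C(C)(C)CC=O | intermediate
9 | methyl (R)-4-hydroxy-2,6,6-trimethylcyclohex-1-ene-1-carboxylate | O[C@@H]1CC(C)=C(C(=O)OC)C(C)(C)C1 | intermediate
10 | methyl (R)-4-(tert-butyldimethylsilyloxy)-2,6,6-trimethylcyclohex-1-ene-1-carboxylate | CC(C)(C)[Si](C)(C)O[C@@H]1CC(C)=C(C(=O)OC)C(C)(C)C1 | intermediate
11 | [(R)-4-(tert-butyldimethylsilyloxy)-2,6,6-trimethylcyclohex-1-en-1-yl]methanol | CC(C)(C)[Si](C)(C)O[C@@H]1CC(C)=C(CO)C(C)(C)C1 | intermediate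
12 | (R)-4-(tert-butyldimethylsilyloxy)-2,6,6-trimethylcyclohex-1-ene-1-carbaldehyde | CC(C)(C)[Si](C)(C)O[C@@H]1CC(C)=C(C=O)C(C)(C)C1 | intermediate
13 | tert-butyl{[(R)-4-ethynyl-3,5,5-trimethylcyclohex-3-en-1-yl]oxy}dimethylsilane | CC(C)(C)[Si](C)(C)O[C@@H]1CC(C)=C(C#C)C(C)(C)C1 | intermediate
14 | (R)-4-ethynyl-3,5,5-trimethylcyclohex-3-en-1-ol | O[C@@H]1CC(C)=C(C#C)C(C)(C)C1 | intermediate
15 | (R)-4-ethynyl-3,5,5-trimethylcyclohex-3-en-1-yl acetate | CC(=O)O[C@@H]1CC(C)=C(C#C)C(C)(C)C1 | intermediate
16 | but-2-yn-1-ol | CC#CCO | starting material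
17 | (E)-alkenylzirconocene chloride of but-2-yn-1-ol, oxygen bound to a second Cp2ZrCl unit | C/C(=C\CO[Zr](Cl)(C1C=CC=C1)C1C=CC=C1)[Zr](Cl)(C1C=CC=C1)C1C=CC=C1 | intermediate
18 | (E)-3-iodobut-2-en-1-ol | I/C(C)=C/CO | intermediate
19 | (E)-1-bromo-3-iodobut-2-ene | I/C(C)=C/CBr | intermediate
20 | diethyl [(E)-3-iodobut-2-en-1-yl]phosphonate | CCOP(=O)(OCC)C/C=C(\C)I | intermediate
21 | diethyl {(E)-5-[(R)-4-acetoxy-2,6,6-trimethylcyclohex-1-en-1-yl]-3-methylpent-2-en-4-yn-1-yl}phosphonate | CC(=O)O[C@@H]1CC(C)=C(C#C/C(C)=C/CP(=O)(OCC)OCC)C(C)(C)C1 | intermediate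
22 | (2E,4E,6E)-2,7-dimethylocta-2,4,6-trienedial | O=C/C(C)=C/C=C/C=C(C)/C=O | starting material
23 | (2E,4E,6E,8E,10E)-13-[(R)-4-acetoxy-2,6,6-trimethylcyclohex-1-en-1-yl]-2,7,11-trimethyltrideca-2,4,6,8,10-pentaen-12-ynal | CC(=O)O[C@@H]1CC(C)=C(C#C/C(C)=C/C=C/C(C)=C/C=C/C=C(C)/C=O)C(C)(C)C1 | intermediate
24 | [(1R,4S,6R)-4-(tert-butyldimethylsilyloxy)-2,2,6-trimethyl-7-oxabicyclo[4.1.0]heptan-1-yl]methanol | OC[C@@]12O[C@]1(C)C[C@@H](O[Si](C)(C)C(C)(C)C)CC2(C)C | intermediate
25 | (1S,4S,6R)-4-(tert-butyldimethylsilyloxy)-2,2,6-trimethyl-7-oxabicyclo[4.1.0]heptane-1-carbaldehyde | O=C[C@@]12O[C@]1(C)C[C@@H](O[Si](C)(C)C(C)(C)C)CC2(C)C | intermediate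
26 | (1S,4S,6R)-4-(tert-butyldimethylsilyloxy)-1-ethenyl-2,2,6-trimethyl-7-oxabicyclo[4.1.0]heptane | C=C[C@@]12O[C@]1(C)C[C@@H](O[Si](C)(C)C(C)(C)C)CC2(C)C | intermediate
27 | B-alkyl-9-BBN adduct of 26 (boron on C8) | C1CC2CCCC(C1)B2CC[C@@]34O[C@]3(C)C[C@@H](O[Si](C)(C)C(C)(C)C)CC4(C)C | intermediate
28 | 2-[(1S,4S,6R)-4-(tert-butyldimethylsilyloxy)-2,2,6-trimethyl-7-oxabicyclo[4.1.0]heptan-1-yl]ethanol | OCC[C@@]12O[C@]1(C)C[C@@H](O[Si](C)(C)C(C)(C)C)CC2(C)C | intermediate
29 | 2-[(1S,4S,6R)-4-(tert-butyldimethylsilyloxy)-2,2,6-trimethyl-7-oxabicyclo[4.1.0]heptan-1-yl]acetaldehyde | O=CC[C@@]12O[C@]1(C)C[C@@H](O[Si](C)(C)C(C)(C)C)CC2(C)C | intermediate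
30 | diethyl {(E)-4-hydroxy-3-methyl-5-[(1S,4S,6R)-4-(tert-butyldimethylsilyloxy)-2,2,6-trimethyl-7-oxabicyclo[4.1.0]heptan-1-yl]pent-2-en-1-yl}phosphonate (C8 epimers) | CCOP(=O)(OCC)C/C=C(\C)C(O)C[C@@]12O[C@]1(C)C[C@@H](O[Si](C)(C)C(C)(C)C)CC2(C)C | intermediate
31 | diethyl {(E)-4-hydroxy-5-[(1S,4S,6R)-4-hydroxy-2,2,6-trimethyl-7-oxabicyclo[4.1.0]heptan-1-yl]-3-methylpent-2-en-1-yl}phosphonate (C8 epimers) | CCOP(=O)(OCC)C/C=C(\C)C(O)C[C@@]12O[C@]1(C)C[C@@H](O)CC2(C)C | intermediate
32 | diethyl {(E)-5-[(1S,4S,6R)-4-hydroxy-2,2,6-trimethyl-7-oxabicyclo[4.1.0]heptan-1-yl]-3-methyl-4-oxopent-2-en-1-yl}phosphonate | CCOP(=O)(OCC)C/C=C(\C)C(=O)C[C@@]12O[C@]1(C)C[C@@H](O)CC2(C)C | intermediate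
33 | (3S,5R,6S,3'R)-3'-acetoxy-5,6-epoxy-3-hydroxy-7',8'-didehydro-5,6,7,8-tetrahydro-β,β-caroten-8-one (CNP0217594.1) | CC(=O)O[C@@H]1CC(C)=C(C#C/C(C)=C/C=C/C(C)=C/C=C/C=C(C)/C=C/C=C(\C)C(=O)C[C@@]23O[C@]2(C)C[C@@H](O)CC3(C)C)C(C)(C)C1 | target

Total step count: 25. Longest linear sequence: 16 (steps 1–7 and 17–25).

Steps most likely to fail

1. Step 5.
What may go wrong: the catalyst may discriminate the aldehyde faces poorly for one or both enantiomers of the substrate. Proton loss may stall at unconjugated alkene isomers. The ester-deactivated alkene may react too slowly.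
Fallback: ring closure and stereocontrol are separated, using known chemistry only. The fallback sets out from 8. Me2AlCl (CH2Cl2, −78 to 0 °C) induces the Lewis-acid carbonyl-ene cyclisation to racemic methyl 4-hydroxy-2,2-dimethyl-6-methylidenecyclohexane-1-carboxylate F1. DBU in warm toluene then moves the double bond into conjugation to give racemic methyl 4-hydroxy-2,6,6-trimethylcyclohex-1-ene-1-carboxylate F2. Lipase-catalysed acetylation (lipase from Burkholderia cepacia, vinyl acetate, t-BuOMe) resolves F2. By the empirical size rule for secondary alcohols it should acylate the enantiomer whose larger CH2–CMe2 flank has the higher priority. That gives methyl (R)-4-acetoxy-2,6,6-trimethylcyclohex-1-ene-1-carboxylate F3 beside unreacted methyl (S)-4-hydroxy-2,6,6-trimethylcyclohex-1-ene-1-carboxylate F4. After separation, methanolysis of F3 (K2CO3, MeOH) comes back to the route at 9.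

2. Step 25.
What may go wrong: enolisation toward C7 may open the epoxide. The stabilised anion may add sluggishly to the deactivated polyenal. The C9=C10 geometry may be lost in the delocalised anion.
Fallback: the olefination is run one oxidation level lower, where no β,γ-epoxy ketone exists. The fallback sets out from 30. Double deprotonation (LiN(i-Pr)2, 2.1 equiv, THF, −78 °C) and addition of 23 should give (3S,5R,6S,3'R)-3'-acetoxy-3-(tert-butyldimethylsilyloxy)-5,6-epoxy-7',8'-didehydro-5,6,7,8-tetrahydro-β,β-caroten-8-ol F5. Bu4NF buffered with AcOH frees C3–OH to give (3S,5R,6S,3'R)-3'-acetoxy-5,6-epoxy-7',8'-didehydro-5,6,7,8-tetrahydro-β,β-carotene-3,8-diol F6. MnO2 in CH2Cl2 then oxidises only the allylic C8 carbinol, which comes back to the route at 33.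

3. Step 4.
What may go wrong: aldehyde selectivity may erode. Palladium hydride may move the isopropenyl double bond into conjugation. Coordination of the diene ester may slow turnover.
Fallback: oxygen is brought in through boron instead of palladium. The fallback sets out from 7. Hydroboration with catecholborane catalysed by RhCl(PPh3)3 (THF, rt) is selective for the monosubstituted alkene and gives methyl 5-(1,3,2-benzodioxaborol-2-yl)-3,3-dimethyl-2-(prop-1-en-2-yl)pentanoate F7. Oxidation with H2O2 at pH 7 gives methyl 5-hydroxy-3,3-dimethyl-2-(prop-1-en-2-yl)pentanoate F8. F8 is oxidised at once with Dess–Martin periodinane, before it can lactonise, which comes back to the route at 8.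

Further compounds
F1 | step 5 | methyl 4-hydroxy-2,2-dimethyl-6-methylidenecyclohexane-1-carboxylate (racemic diastereomer mixture) | COC(=O)C1C(=C)CC(O)CC1(C)C
F2 | step 5 | methyl 4-hydroxy-2,6,6-trimethylcyclohex-1-ene-1-carboxylate (racemic) | OC1CC(C)=C(C(=O)OC)C(C)(C)C1
F3 | step 5 | methyl (R)-4-acetoxy-2,6,6-trimethylcyclohex-1-ene-1-carboxylate | CC(=O)O[C@@H]1CC(C)=C(C(=O)OC)C(C)(C)C1
F4 | step 5 | methyl (S)-4-hydroxy-2,6,6-trimethylcyclohex-1-ene-1-carboxylate | O[C@H]1CC(C)=C(C(=O)OC)C(C)(C)C1
F5 | step 25 | (3S,5R,6S,3'R)-3'-acetoxy-3-(tert-butyldimethylsilyloxy)-5,6-epoxy-7',8'-didehydro-5,6,7,8-tetrahydro-β,β-caroten-8-ol (C8 epimers) | CC(=O)O[C@@H]1CC(C)=C(C#C/C(C)=C/C=C/C(C)=C/C=C/C=C(C)/C=C/C=C(\C)C(O)C[C@@]23O[C@]2(C)C[C@@H](O[Si](C)(C)C(C)(C)C)CC3(C)C)C(C)(C)C1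
F6 | step 25 | (3S,5R,6S,3'R)-3'-acetoxy-5,6-epoxy-7',8'-didehydro-5,6,7,8-tetrahydro-β,β-carotene-3,8-diol (C8 epimers) | CC(=O)O[C@@H]1CC(C)=C(C#C/C(C)=C/C=C/C(C)=C/C=C/C=C(C)/C=C/C=C(\C)C(O)C[C@@]23O[C@]2(C)C[C@@H](O)CC3(C)C)C(C)(C)C1
F7 | step 4 | methyl 5-(1,3,2-benzodioxaborol-2-yl)-3,3-dimethyl-2-(prop-1-en-2-yl)pentanoate (racemic) | COC(=O)C(C(C)=C)C(C)(C)CCB1Oc2ccccc2O1
F8 | step 4 | methyl 5-hydroxy-3,3-dimethyl-2-(prop-1-en-2-yl)pentanoate (racemic) | COC(=O)C(C(C)=C)C(C)(C)CCO
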